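I began with an easy subtraction. The questions and charges are these:

| flask | left-handed substrate | right-handed substrate | reagent | free catalyst | impurity | remark |
|---|---|---|---|---|---|---|
| winter | 10 mM | 10 mM | 30 mM | 1 mM | 0.74 mM | run made earlier |
| flask | 10 mM | 10 mM | 30.0 mM | 1.0 mM | 0.37 mM |  |

winter run (percent of the left-handed substrate and right-handed substrate together charged)

| time / min | left-handed product / % | left-handed substrate / % |
|---|---|---|
| 0.833 | 0.9 | 49.9 |
| 2.50 | 4.3 | 45.5 |
| 5.00 | 6.7 | 43.8 |
| 6.00 | 7.1 | 42.6 |
| 10.0 | 12.1 | 38.8 |
| 12.0 | 14.1 | 37.2 |
| 15.0 | 16.2 | 34.6 |

(each reading ± 0.5 percentage points)

- free catalyst is single-handed; left-handed substrate and right-handed substrate are mirror images of each other, charged as a racemate, each of them at the stated concentration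
- the numbers in the tables scatter with a standard deviation of 0.5 percentage points
- no earlier run changes the charge of impurity; that part of a forecast is a guess
- no earlier run changes the charge of reagent; that part of a forecast is a guess

- apparent order in reagent when 10 % of the left-handed substrate and right-handed substrate together are converted (percent change of the rate of making left-handed product for one percent more reagent charged)

In this flask, a conversion of 10 % of both substrates together means 2.00 mM of substrate gone. Reagent was never measured, so I assumed one reagent per substrate turned, and that leaves 28.0 mM of the 30.0 mM charged. The question compares flasks at equal conversion, not at equal time. A percent more reagent charged therefore leaves the amount used unchanged, and the reagent standing at that point rises by slightly more than a percent. I called the charge of reagent over the reagent standing at that conversion the stretch, S, and for this flask S is 1.07. If the rate is first order in reagent, which is my guess and which no run tested, and if the substrates and free catalyst at that conversion stay as they were when the charge of reagent changes, the apparent order equals S.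

The winter run looks nearly the same but carried twice the impurity. Its S is 1.07, the same as here: S is built from the reagent charged and the substrate turned, and impurity is in neither term. Impurity may change when a flask reaches that conversion, but on my assumption of one reagent per substrate turned the reagent standing there is the same, so the two runs end at one S.

The forecast gave 0.6, with a range of 0.05 to 1.05, and said: “No run varies reagent, so this is largely a prior.” My S stands above its high end.

The flask gave 1.1.

    reagent + free catalyst + left-handed substrate → free catalyst + left-handed product (k = 60.9 /M²/s)
    reagent + free catalyst + right-handed substrate → free catalyst + right-handed product (k = 28.8 /M²/s)
    free catalyst + impurity → spent catalyst A (k = 434 /M/s)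
    2 free catalyst → spent catalyst B (k = 0.125 /M/s)

That result lies in line with S, and both substrate steps in the scheme are first order in reagent. In the flask, the impurity passed into spent catalyst A early: 100 % of that step's turnover up to 80.0 min was done by 16.0 min, and spent catalyst A stood at 37.0 % of the catalyst charged at 8.00 min and at 37.0 % at 80.0 min. Both substrate steps ran on the free catalyst remaining, which fell from 58.5 % at 8.00 min to 35.9 % at 80.0 min as spent catalyst B rose to 27.1 %, and by then reagent stood at 46.0 % of its charge.

The runs stem from a simulated flask for an exercise; scatter was added.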